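The data come from a simulation on assumed constants; scatter was added.

4 questions stand on this flask, the north-west one, and this note hands it over at the bench.

common to all: substrate 0.36 M; reagent 0.396 M; initiator 6.1 mM
- north-west: temperature 5 °C; the very flask that is asked about, followed so far
- east: temperature −10 °C; run made earlier
- flask: temperature 5 °C; time 1.5 h

- north-west (time / min: target / %, substrate / %): 8.00: 19.0, 58.3; 25.0: 33.0, 19.8; 40.0: 37.5, 8.3; 60.0: 38.9, 2.4; 90.0: 39.0, 0
- east (time / min: target / %, substrate / %): 15.0: 10.6, 79.8; 50.0: 14.7, 45.3; 80.0: 15.1, 29.7; 120: 18.0, 13.7; 180: 17.1, 5.6

(readings scatter by 1 percentage point)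

- delta: at 1.5 h take out 90% of the by-product then present, then wait 1.5 h
- alpha: at 1.5 h raise the temperature by 15 K, then wait 1.5 h
- eta: at 1.5 h add reagent, 100% of the amount charged, then wait 1.5 h
- zeta: change nothing and wait 1.5 h more

- the volume of additions can be left aside
- the numbers in the tables scatter with a standard deviation of 1 percentage point

- target, in percent of the substrate first charged, at 1.5 h
- the remedy with the largest gain of target, or "none" below 2 percentage points (delta / alpha / eta / zeta / none)
- target present, in percent of the substrate first charged, after alpha
- target present, in percent of the substrate first charged, after zeta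

This flask holds c(reagent) = 0.396 M against c(substrate) = 0.36 M, more reagent than substrate, and the reading at 90.0 min puts substrate at 0%. That last reading gives 39.0% for target over substrate consumed, and this ratio, once it stops moving, is what we carry: the plateau share. In this flask it reads 45.6% at 8.00 min and 39.9% at 60.0 min. The east flask, at −10 °C, reads 18.1% at 180 min.

So when you come at 1.5 h, expect target at about 39.0% of the charge. Don't wait for more and don't add reagent: with substrate at 0%, far less than target, we expect neither to move target. Warming is the step to try, since the colder east flask sits lower. Target against the rest of the consumed substrate stands at 0.639 here and 0.221 in the east flask, a factor 2.89 over 15 K. One more such factor gives our share of 64.9%, higher than the forecast's.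

The forecast gives 39% (37.5% to 40.5%) now, 39% (37% to 40.5%) after waiting, 62% (55% to 69%) after warming, and names alpha, holding that “waiting or adding reagent changes nothing”.

    initiator → 2 initiating radical (k = 2.30 × 10⁻⁶ /s, Ea = 98.0 kJ/mol)
    substrate + second chain carrier → by-product + first chain carrier (k = 2.90 × 10⁵ /M/s, Ea = 13.0 kJ/mol)
    substrate + initiating radical → capped initiator + first chain carrier (k = 3.40 × 10⁷ /M/s, Ea = 17.0 kJ/mol)
    target ⇌ isomer of the product (K = 1.60, k = 0.0120 /s, Ea = 72.0 kJ/mol, ΔH = −42.0 kJ/mol)
    reagent + first chain carrier → target + second chain carrier (k = 7.30 × 10⁵ /M/s, Ea = 12.0 kJ/mol)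
    2 second chain carrier → ended chains (k = 1.00 × 10⁹ /M/s, Ea = 10.0 kJ/mol)
    (constants at 5 °C)

This flask gives 38.4% at 1.5 h, 38.5% after waiting and 61.3% after warming, so alpha gains 23 points, far more than any other remedy. With 0.28% of substrate left, the plateau share reckons 38.9% for this flask, which holds 61.4% isomer of the product beside its target. The neighbouring flask has c(substrate) = 0.61 M, so reagent is the limiting reagent: its charge covers 64.9% of that flask's substrate, and the plateau share reckons 25.3% target. That neighbour ends at 25.0% target, with 0% of its reagent and 35% of its substrate left.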